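**Assumption:** the target has no stereocentre and no stereogenic double bond, so no enantiocontrol is needed; it is delivered as the free hydrogen sulfate drawn, released from its sodium salt in the last operation.

## Retrosynthetic overview

1. Target ⇐ hydrogenolysis of four benzyl ethers ⇐ sulfation of the only free phenol (6-OH) of 5,7,3',4'-tetra-O-benzyl-6-hydroxyluteolin.
2. Ring C (pyranone, formed last) ⇐ iodine/DMSO oxidative cyclization of a 2'-hydroxychalcone; the O-6 MOM group is removed in the same operation.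
3. Chalcone ⇐ intermolecular Claisen–Schmidt aldol condensation of a ring A acetophenone with 3,4-bis(benzyloxy)benzaldehyde (ring B). This forms the future C2–C3 bond; rings A and B are bought preformed.
4. Ring A acetophenone ⇐ 2,4,6-trihydroxyacetophenone by 4,6-dibenzylation, Elbs para-hydroxylation (the future O-6) and selective MOM protection of the new OH.

## Route

**Step 1**
Reactants: 1 2,4,6-trihydroxyacetophenone
Product: 2 1-[2,4-bis(benzyloxy)-6-hydroxyphenyl]ethanone
Conditions: BnBr (2.1 equiv), K2CO3 (2.2 equiv), DMF, rt → 40 °C, N2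
Reagents that add atoms: benzyl bromide, BrCc1ccccc1
Why: Williamson ether synthesis; once one ortho OH is benzylated, the remaining ortho OH is locked in a hydrogen bond to the acetyl carbonyl and stays free.

**Step 2**
Reactants: 2 1-[2,4-bis(benzyloxy)-6-hydroxyphenyl]ethanone
Product: 4 1-[2,4-bis(benzyloxy)-3,6-dihydroxyphenyl]ethanone, via potassium aryl sulfate 3 (not isolated)
Conditions: K2S2O8 (1.2 equiv), 10% aq NaOH–pyridine, 10–20 °C, 24 h; extract unreacted 2; then aq HCl (pH 1), 80 °C, 45 min, N2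
Reagents that add atoms: potassium peroxodisulfate, [K+].[K+].[O-]S(=O)(=O)OOS(=O)(=O)[O-]
Why: Elbs persulfate oxidation; the phenoxide attacks the peroxide oxygen through the carbon para to the free OH, and the resulting aryl sulfate is hydrolysed by acid to the hydroquinone while the benzyl ethers survive.

**Step 3**
Reactants: 4 1-[2,4-bis(benzyloxy)-3,6-dihydroxyphenyl]ethanone
Product: 5 1-[2,4-bis(benzyloxy)-6-hydroxy-3-(methoxymethoxy)phenyl]ethanone
Conditions: MOMCl (1.2 equiv), K2CO3 (1.5 equiv), acetone, 0 °C → rt, N2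
Reagents that add atoms: chloromethyl methyl ether, COCCl
Why: Selective O-alkylation (Williamson-type acetal formation) of the non-chelated OH; the OH ortho to the acetyl group is hydrogen-bonded and unreactive under mild base.

**Step 4**
Reactants: 5 1-[2,4-bis(benzyloxy)-6-hydroxy-3-(methoxymethoxy)phenyl]ethanone; 6 3,4-bis(benzyloxy)benzaldehyde
Product: 8 (E)-1-[2,4-bis(benzyloxy)-6-hydroxy-3-(methoxymethoxy)phenyl]-3-[3,4-bis(benzyloxy)phenyl]prop-2-en-1-one, via aldol adduct 7 (not isolated)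
Conditions: KOH (50% aq, 10 equiv), EtOH–THF, rt, 36 h, N2; neutralise with AcOH to pH 6
Reagents that add atoms: none
Why: Claisen–Schmidt crossed aldol condensation of the methyl ketone enolate with a non-enolisable aldehyde, followed by E1cB dehydration to the conjugated E-alkene; MOM and benzyl ethers are base-stable.

**Step 5**
Reactants: 8 (E)-chalcone
Product: 11 5,7-bis(benzyloxy)-2-[3,4-bis(benzyloxy)phenyl]-6-hydroxy-4H-chromen-4-one, via flavanone 9 (not isolated), via MOM-protected flavone 10 (not isolated)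
Conditions: I2 (0.1 equiv), DMSO, 120 °C, 3 h; aq Na2S2O3 wash; crude then HCl (2 M) in MeOH–THF, 50 °C, 3 h
Reagents that add atoms: none
Why: Iodine-mediated oxidative cyclization of the 2'-hydroxychalcone (oxa-Michael closure, α-iodination and loss of HI, DMSO as terminal oxidant) builds ring C, and the following acid-catalysed acetal cleavage removes MOM, converging any material that lost it earlier, while benzyl ethers tolerate dilute HCl.

**Step 6**
Reactants: 11 5,7-bis(benzyloxy)-2-[3,4-bis(benzyloxy)phenyl]-6-hydroxy-4H-chromen-4-one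
Product: 13 sodium 5,7-bis(benzyloxy)-2-[3,4-bis(benzyloxy)phenyl]-4-oxo-4H-chromen-6-yl sulfate, via pyridinium sulfate salt 12 (not isolated)
Conditions: SO3·pyridine (8 equiv), pyridine, 60 °C, 12 h; then aq NaHCO3 to pH 8; silica (CH2Cl2–MeOH)
Reagents that add atoms: sulfur trioxide–pyridine complex, O=S(=O)([O-])[n+]1ccccc1; sodium hydrogen carbonate, [Na+].OC([O-])=O
Why: O-sulfation of a phenol with an amine–SO3 complex; the 6-OH is the only free hydroxyl, so the regiochemistry is unambiguous, and the salt is kept basic to protect the sulfate.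

**Step 7**
Reactants: 13 sodium 5,7-bis(benzyloxy)-2-[3,4-bis(benzyloxy)phenyl]-4-oxo-4H-chromen-6-yl sulfate
Product: 15 2-(3,4-dihydroxyphenyl)-5,7-dihydroxy-4-oxo-4H-chromen-6-yl hydrogen sulfate, via the target's sodium salt 14 (not isolated)
Conditions: H2 (1 atm), 10% Pd/C, THF–MeOH (1:1), rt; filter; then 0.1 M HCl (1.0 equiv), 0 °C, C18 desalting (H2O → MeOH), lyophilise
Reagents that add atoms: none
Why: Catalytic hydrogenolysis cleaves the four benzyl ethers while the aryl sulfate monoester and the flavone enone are inert at 1 atm, and brief cold protonation gives the hydrogen sulfate form.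

## Compound list

1 | 2,4,6-trihydroxyacetophenone | CC(=O)c1c(O)cc(O)cc1O | starting material
2 | 1-[2,4-bis(benzyloxy)-6-hydroxyphenyl]ethanone | CC(=O)c1c(O)cc(OCc2ccccc2)cc1OCc1ccccc1 | intermediate
3 | potassium 3-acetyl-2,6-bis(benzyloxy)-4-hydroxyphenyl sulfate | CC(=O)c1c(O)cc(OCc2ccccc2)c(OS(=O)(=O)[O-])c1OCc1ccccc1.[K+] | intermediate (not isolated)
4 | 1-[2,4-bis(benzyloxy)-3,6-dihydroxyphenyl]ethanone | CC(=O)c1c(O)cc(OCc2ccccc2)c(O)c1OCc1ccccc1 | intermediate
5 | 1-[2,4-bis(benzyloxy)-6-hydroxy-3-(methoxymethoxy)phenyl]ethanone | CC(=O)c1c(O)cc(OCc2ccccc2)c(OCOC)c1OCc1ccccc1 | intermediate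
6 | 3,4-bis(benzyloxy)benzaldehyde | O=Cc1ccc(OCc2ccccc2)c(OCc2ccccc2)c1 | starting material
7 | 1-[2,4-bis(benzyloxy)-6-hydroxy-3-(methoxymethoxy)phenyl]-3-[3,4-bis(benzyloxy)phenyl]-3-hydroxypropan-1-one (racemic aldol adduct) | O=C(CC(O)c1ccc(OCc2ccccc2)c(OCc2ccccc2)c1)c1c(O)cc(OCc2ccccc2)c(OCOC)c1OCc1ccccc1 | intermediate (not isolated)
8 | (E)-1-[2,4-bis(benzyloxy)-6-hydroxy-3-(methoxymethoxy)phenyl]-3-[3,4-bis(benzyloxy)phenyl]prop-2-en-1-one | O=C(/C=C/c1ccc(OCc2ccccc2)c(OCc2ccccc2)c1)c1c(O)cc(OCc2ccccc2)c(OCOC)c1OCc1ccccc1 | intermediate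
9 | 5,7-bis(benzyloxy)-2-[3,4-bis(benzyloxy)phenyl]-6-(methoxymethoxy)chroman-4-one (racemic flavanone) | O=C1CC(c2ccc(OCc3ccccc3)c(OCc3ccccc3)c2)Oc2cc(OCc3ccccc3)c(OCOC)c(OCc3ccccc3)c21 | intermediate (not isolated)
10 | 5,7-bis(benzyloxy)-2-[3,4-bis(benzyloxy)phenyl]-6-(methoxymethoxy)-4H-chromen-4-one | O=c1cc(-c2ccc(OCc3ccccc3)c(OCc3ccccc3)c2)oc2cc(OCc3ccccc3)c(OCOC)c(OCc3ccccc3)c12 | intermediate (not isolated)
11 | 5,7-bis(benzyloxy)-2-[3,4-bis(benzyloxy)phenyl]-6-hydroxy-4H-chromen-4-one | O=c1cc(-c2ccc(OCc3ccccc3)c(OCc3ccccc3)c2)oc2cc(OCc3ccccc3)c(O)c(OCc3ccccc3)c12 | intermediate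
12 | pyridinium 5,7-bis(benzyloxy)-2-[3,4-bis(benzyloxy)phenyl]-4-oxo-4H-chromen-6-yl sulfate | O=c1cc(-c2ccc(OCc3ccccc3)c(OCc3ccccc3)c2)oc2cc(OCc3ccccc3)c(OS(=O)(=O)[O-])c(OCc3ccccc3)c12.c1cc[nH+]cc1 | intermediate (not isolated)
13 | sodium 5,7-bis(benzyloxy)-2-[3,4-bis(benzyloxy)phenyl]-4-oxo-4H-chromen-6-yl sulfate | O=c1cc(-c2ccc(OCc3ccccc3)c(OCc3ccccc3)c2)oc2cc(OCc3ccccc3)c(OS(=O)(=O)[O-])c(OCc3ccccc3)c12.[Na+] | intermediate
14 | sodium 2-(3,4-dihydroxyphenyl)-5,7-dihydroxy-4-oxo-4H-chromen-6-yl sulfate | O=c1cc(-c2ccc(O)c(O)c2)oc2cc(O)c(OS(=O)(=O)[O-])c(O)c12.[Na+] | intermediate (not isolated)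
15 | 2-(3,4-dihydroxyphenyl)-5,7-dihydroxy-4-oxo-4H-chromen-6-yl hydrogen sulfate (achiral) | O=c1cc(-c2ccc(O)c(O)c2)oc2cc(O)c(OS(=O)(=O)O)c(O)c12 | target

## Summary

Total step count: 7. Longest linear sequence: 7 steps (1 → 15); aldehyde 6 is purchased.

**Steps most likely to fail, with fallbacks**

Step 2 (Elbs oxidation: low conversion and tar formation are typical). The fallback sets out from 2. The para-unsubstituted phenol is oxidised with PhI(OCOCF3)2 (2.2 equiv) in MeCN–H2O at 0 °C to 2-acetyl-3,5-bis(benzyloxy)cyclohexa-2,5-diene-1,4-dione F1. The quinone is then reduced with Na2S2O4 in EtOAc–H2O to the hydroquinone, which comes back to the route at 4.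

Step 5 (oxidative cyclization: HI may strip the benzyl ether next to the carbonyl, and aurone formation can compete). The fallback sets out from 5 and replaces the chalcone pathway by an intermolecular Claisen condensation. The dianion of 5 (LiN(SiMe3)2, 3.5 equiv, THF, −78 °C → rt) is acylated with commercial methyl 3,4-bis(benzyloxy)benzoate (COC(=O)c1ccc(OCc2ccccc2)c(OCc2ccccc2)c1). This gives 1-[2,4-bis(benzyloxy)-6-hydroxy-3-(methoxymethoxy)phenyl]-3-[3,4-bis(benzyloxy)phenyl]propane-1,3-dione F2. Acid cyclodehydration with HCl in MeOH–THF at 60 °C closes ring C and removes the MOM group in the same pot, coming back to the route at 11.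

Step 6 (sulfation of a phenol flanked by two benzyloxy groups may be sluggish, and the salt is awkward to purify). The fallback sets out from 11. The phenoxide (NaH, THF, 0 °C) is trapped with 2,2,2-trichloroethyl chlorosulfate (ClS(=O)(=O)OCC(Cl)(Cl)Cl) to give the neutral, chromatographable diester 5,7-bis(benzyloxy)-2-[3,4-bis(benzyloxy)phenyl]-4-oxo-4H-chromen-6-yl 2,2,2-trichloroethyl sulfate F3. Reductive unmasking with Zn dust and HCO2NH4 in MeOH gives ammonium 5,7-bis(benzyloxy)-2-[3,4-bis(benzyloxy)phenyl]-4-oxo-4H-chromen-6-yl sulfate F4. Evaporation from aqueous NaHCO3 exchanges the cation and comes back to the route at 13.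

## Further compounds

F1 | step 2 | 2-acetyl-3,5-bis(benzyloxy)cyclohexa-2,5-diene-1,4-dione | CC(=O)C1=C(OCc2ccccc2)C(=O)C(OCc2ccccc2)=CC1=O
F2 | step 5 | 1-[2,4-bis(benzyloxy)-6-hydroxy-3-(methoxymethoxy)phenyl]-3-[3,4-bis(benzyloxy)phenyl]propane-1,3-dione | O=C(CC(=O)c1ccc(OCc2ccccc2)c(OCc2ccccc2)c1)c1c(O)cc(OCc2ccccc2)c(OCOC)c1OCc1ccccc1
F3 | step 6 | 5,7-bis(benzyloxy)-2-[3,4-bis(benzyloxy)phenyl]-4-oxo-4H-chromen-6-yl 2,2,2-trichloroethyl sulfate | O=c1cc(-c2ccc(OCc3ccccc3)c(OCc3ccccc3)c2)oc2cc(OCc3ccccc3)c(OS(=O)(=O)OCC(Cl)(Cl)Cl)c(OCc3ccccc3)c12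
F4 | step 6 | ammonium 5,7-bis(benzyloxy)-2-[3,4-bis(benzyloxy)phenyl]-4-oxo-4H-chromen-6-yl sulfate | O=c1cc(-c2ccc(OCc3ccccc3)c(OCc3ccccc3)c2)oc2cc(OCc3ccccc3)c(OS(=O)(=O)[O-])c(OCc3ccccc3)c12.[NH4+]
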